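**Retrosynthetic overview**
- The target comes from global O-debenzylation of its tetrabenzyl ether. The two aryl ketone C–C bonds come from a Pd/Cu thioester–boronic acid coupling between an oxolane-3,4-bis(thioester) and 2,4-bis(benzyloxy)phenylboronic acid (made from resorcinol).
- The two C2/C5–aryl bonds and both of these stereocentres come from a twofold amide-directed, Pd-catalysed C(sp3)–H arylation of (3R,4R)-oxolane-3,4-bis(quinolin-8-ylamide) with 4-(benzyloxy)iodobenzene (from 4-iodophenol). Each amide delivers its aryl group cis to itself, which gives the 2,3-cis/3,4-trans/4,5-cis pattern.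
- The oxolane (the only ring made) comes from a [3+2] cycloaddition of the parent carbonyl ylide (from Me3SiCH2OH, formaldehyde, HCl, then CsF) to fumaroyl bis-camphorsultam (from fumaryl chloride). This sets C3/C4.
- Order: oxolane ring first, then the C2/C5 aryl groups, then the aroyl groups. All benzene rings come from the starting materials.

Assumption: the carbonyl ylide attacks the Cα-si faces of the (2S)-sultam fumaramide 5 (mirror image of the Cα-re preference of thermal additions to (2R)-N-enoylsultams); formaldehyde is counted as the starting material behind paraformaldehyde.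

**Step 1**
Reactants: 1 (trimethylsilyl)methanol; 2 formaldehyde (as paraformaldehyde)
Product: 3 [(chloromethoxy)methyl]trimethylsilane
Conditions: (CH2O)n, HCl (g), CH2Cl2, 0 °C; CaCl2; distil
Reagents that add atoms: hydrogen chloride, Cl
Why: Chloromethylation of an alcohol (hemiacetal formation, then substitution of OH by chloride) gives the α-chloro ether.

**Step 2**
Reactants: 4 fumaryl chloride
Product: 5 N,N'-fumaroylbis[(2S)-bornane-10,2-sultam]
Conditions: (1R)-(+)-2,10-camphorsultam (2.1 equiv), NaH, toluene, 0 °C to rt; then 4, rt, 12 h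
Reagents that add atoms: (1R)-(+)-2,10-camphorsultam [(2S)-bornane-10,2-sultam], CC1(C)[C@H]2CC[C@@]13CS(=O)(=O)N[C@H]3C2
Why: N-acylation of the sodium sulfonamide by the diacid chloride (Schotten–Baumann-type acylation) gives the crystalline chiral fumaramide with the E double bond untouched.

**Step 3**
Reactants: 5 N,N'-fumaroylbis[(2S)-bornane-10,2-sultam]; 3 [(chloromethoxy)methyl]trimethylsilane
Product: 7 (3R,4R)-oxolane-3,4-diylbis{[(2S)-bornane-10,2-sultam-N-yl]methanone}, via carbonyl ylide 6 (not isolated)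
Conditions: 3 (2 equiv), CsF (3 equiv), MeCN–CH2Cl2, rt, 24 h; recrystallise to one diastereomer
Reagents that add atoms: none
Why: Fluoride-triggered 1,3-elimination gives the parent carbonyl ylide, whose concerted suprafacial 1,3-dipolar [3+2] cycloaddition keeps the E geometry (3,4-trans) and, through the facial bias of the two sultams (attack at the Cα-si faces), sets C3 and C4 as (3R,4R).

**Step 4**
Reactants: 7 (3R,4R)-oxolane-3,4-diylbis{[(2S)-bornane-10,2-sultam-N-yl]methanone}
Product: 8 (3R,4R)-N3,N4-di(quinolin-8-yl)oxolane-3,4-dicarboxamide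
Conditions: 8-aminoquinoline (3 equiv), AlMe3 (3 equiv), CH2Cl2, 0 to 40 °C; aq. potassium sodium tartrate
Reagents that add atoms: 8-aminoquinoline, Nc1cccc2cccnc12
Why: Weinreb-type aminolysis by the dimethylaluminium amide of 8-aminoquinoline displaces the activated N-acylsultam and returns the auxiliary, and the trans-3,4 arrangement is the thermodynamic one so it is not epimerised.

**Step 5**
Reactants: 9 4-iodophenol
Product: 10 1-(benzyloxy)-4-iodobenzene
Conditions: BnBr, K2CO3, acetone, reflux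
Reagents that add atoms: benzyl bromide, BrCc1ccccc1
Why: Williamson ether synthesis on the phenoxide.

**Step 6**
Reactants: 8 (3R,4R)-N3,N4-di(quinolin-8-yl)oxolane-3,4-dicarboxamide; 10 1-(benzyloxy)-4-iodobenzene
Product: 12 (2S,3R,4R,5S)-2,5-bis[4-(benzyloxy)phenyl]-N3,N4-di(quinolin-8-yl)oxolane-3,4-dicarboxamide, via monoarylated diamide 11 (not isolated)
Conditions: 10 (5 equiv), Pd(OAc)2 (15 mol%), AgOAc (4 equiv), (BnO)2P(O)OH (30 mol%), t-AmOH, 110 °C, 36 h
Reagents that add atoms: none
Why: Proposed new method: twofold quinolin-8-ylamide-directed arylation of the two O-adjacent CH2 groups of a trans-oxolane-3,4-dicarboxamide, in which each deprotonated amide/quinoline N,N-chelate holds divalent palladium that cleaves only the ring C–H cis to it by concerted metalation–deprotonation (cis-fused 5,5-palladacycle; the trans C–H is out of reach and C4–H is tertiary), the aryl iodide adds oxidatively to give tetravalent palladium, and C–C reductive elimination with retention places each aryl cis to its own amide, so C2 and C5 are set (2S,5S) from C3/C4 and the 2,3-cis/3,4-trans/4,5-cis array results; closest known reaction type: quinolin-8-ylamide-directed cis-selective β-methylene C(sp3)–H arylation of cycloalkane and saturated heterocycle carboxamides with aryl iodides under Pd(OAc)2/AgOAc.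

**Step 7**
Reactants: 12 (2S,3R,4R,5S)-2,5-bis[4-(benzyloxy)phenyl]-N3,N4-di(quinolin-8-yl)oxolane-3,4-dicarboxamide
Product: 13 di-tert-butyl N,N'-{[(2S,3R,4R,5S)-2,5-bis[4-(benzyloxy)phenyl]oxolane-3,4-diyl]dicarbonyl}bis[N-(quinolin-8-yl)carbamate]
Conditions: Boc2O (6 equiv), DMAP (1 equiv), MeCN, 50 °C
Reagents that add atoms: di-tert-butyl dicarbonate, CC(C)(C)OC(=O)OC(=O)OC(C)(C)C
Why: DMAP-catalysed N-acylation (Boc activation) twists the amide out of conjugation and turns the directing group into a leaving group without touching the ring stereocentres.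

**Step 8**
Reactants: 13 di-tert-butyl N,N'-{[(2S,3R,4R,5S)-2,5-bis[4-(benzyloxy)phenyl]oxolane-3,4-diyl]dicarbonyl}bis[N-(quinolin-8-yl)carbamate]
Product: 14 (2S,3R,4R,5S)-2,5-bis[4-(benzyloxy)phenyl]oxolane-3,4-dicarboxylic acid
Conditions: LiOH·H2O, 30% H2O2, THF–H2O (3:1), 0 °C; Na2SO3; 1 M HCl to pH 3, 0 °C
Reagents that add atoms: hydrogen peroxide, OO
Why: Nucleophilic acyl substitution by the weakly basic, strongly nucleophilic hydroperoxide anion (as in cleavage of N-acyl imide auxiliaries) cleaves the activated amide at 0 °C without enolising the cis-configured C3/C4 centres.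

**Step 9**
Reactants: 14 (2S,3R,4R,5S)-2,5-bis[4-(benzyloxy)phenyl]oxolane-3,4-dicarboxylic acid
Product: 15 S,S'-diphenyl (2S,3R,4R,5S)-2,5-bis[4-(benzyloxy)phenyl]oxolane-3,4-bis(carbothioate)
Conditions: PhSSPh (3 equiv), PBu3 (3 equiv), MeCN, rt
Reagents that add atoms: diphenyl disulfide, c1ccc(SSc2ccccc2)cc1
Why: Mukaiyama-type redox condensation (thiophosphonium activation of the acid, then thiolate attack) gives the thioester under neutral conditions that keep the epimerisable centres intact.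

**Step 10**
Reactants: 16 resorcinol
Product: 17 1,3-bis(benzyloxy)benzene
Conditions: BnBr (2.2 equiv), K2CO3, DMF, rt
Reagents that add atoms: benzyl bromide, BrCc1ccccc1
Why: Double Williamson ether synthesis.

**Step 11**
Reactants: 17 1,3-bis(benzyloxy)benzene
Product: 18 2,4-bis(benzyloxy)-1-bromobenzene
Conditions: NBS (1.0 equiv), MeCN, 0 °C to rt
Reagents that add atoms: N-bromosuccinimide, O=C1CCC(=O)N1Br
Why: Electrophilic aromatic bromination goes to C4 (para to one ether, ortho to the other), not to the hindered C2.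

**Step 12**
Reactants: 18 2,4-bis(benzyloxy)-1-bromobenzene
Product: 21 [2,4-bis(benzyloxy)phenyl]boronic acid, via aryllithium 19 (not isolated), via lithium aryltriisopropoxyborate 20 (not isolated)
Conditions: n-BuLi, THF, −78 °C; B(OiPr)3, −78 °C to rt; 1 M HCl
Reagents that add atoms: triisopropyl borate, CC(C)OB(OC(C)C)OC(C)C; water, O
Why: Bromine–lithium exchange, borylation of the aryllithium and hydrolysis of the borate give the boronic acid.

**Step 13**
Reactants: 15 S,S'-diphenyl (2S,3R,4R,5S)-2,5-bis[4-(benzyloxy)phenyl]oxolane-3,4-bis(carbothioate); 21 [2,4-bis(benzyloxy)phenyl]boronic acid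
Product: 22 [(2S,3R,4R,5S)-2,5-bis[4-(benzyloxy)phenyl]oxolane-3,4-diyl]bis{[2,4-bis(benzyloxy)phenyl]methanone}
Conditions: 21 (4 equiv), Pd2(dba)3 (5 mol%), P(2-furyl)3 (20 mol%), CuTC (Cu(O2CC4H3S), 4 equiv), THF, 50 °C
Reagents that add atoms: none
Why: Liebeskind–Srogl coupling, in which zerovalent palladium inserts into the C(acyl)–S bond, the thiophilic monovalent copper carboxylate enables base-free transmetalation from boron, and reductive elimination forms the aryl ketone; the neutral medium leaves C3/C4 unepimerised.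

**Step 14**
Reactants: 22 [(2S,3R,4R,5S)-2,5-bis[4-(benzyloxy)phenyl]oxolane-3,4-diyl]bis{[2,4-bis(benzyloxy)phenyl]methanone}
Product: 23 [(2S,3R,4R,5S)-2,5-bis(4-hydroxyphenyl)oxolane-3,4-diyl]bis[(2,4-dihydroxyphenyl)methanone] (CNP0237262.3)
Conditions: H2 (1 atm), 10% Pd/C, EtOAc–MeOH, rt, monitored and stopped at full debenzylation
Reagents that add atoms: none
Why: Hydrogenolysis of the four aryl benzyl ethers is much faster than cleavage of the hindered cyclic dibenzylic ether or reduction of the aryl ketones, and the neutral conditions cannot epimerise C3/C4.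

**Compound list**
1 | (trimethylsilyl)methanol | C[Si](C)(C)CO | starting material
2 | formaldehyde (used as paraformaldehyde) | C=O | starting material
3 | [(chloromethoxy)methyl]trimethylsilane | C[Si](C)(C)COCCl | intermediate
4 | fumaryl chloride, (E)-but-2-enedioyl dichloride | O=C(Cl)/C=C/C(Cl)=O | starting material
5 | N,N'-fumaroylbis[(2S)-bornane-10,2-sultam] | CC1(C)[C@H]2CC[C@@]13CS(=O)(=O)N(C(=O)/C=C/C(=O)N4[C@H]5C[C@@H]6CC[C@@]5(CS4(=O)=O)C6(C)C)[C@H]3C2 | intermediate
6 | formaldehyde O-methylide (parent carbonyl ylide) | C=[O+][CH2-] | intermediate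
7 | (3R,4R)-oxolane-3,4-diylbis{[(2S)-bornane-10,2-sultam-N-yl]methanone} | O=C(N1[C@H]2C[C@@H]3CC[C@@]2(CS1(=O)=O)C3(C)C)[C@@H]4[C@@H](C(=O)N5[C@H]6C[C@@H]7CC[C@@]6(CS5(=O)=O)C7(C)C)COC4 | intermediate
8 | (3R,4R)-N3,N4-di(quinolin-8-yl)oxolane-3,4-dicarboxamide | O=C(Nc1cccc2cccnc12)[C@@H]1[C@@H](C(=O)Nc2cccc3cccnc23)COC1 | intermediate
9 | 4-iodophenol | Oc1ccc(I)cc1 | starting material
10 | 1-(benzyloxy)-4-iodobenzene | Ic1ccc(OCc2ccccc2)cc1 | intermediate
11 | (2S,3R,4R)-2-[4-(benzyloxy)phenyl]-N3,N4-di(quinolin-8-yl)oxolane-3,4-dicarboxamide | O=C(Nc1cccc2cccnc12)[C@@H]1[C@@H](C(=O)Nc2cccc3cccnc23)CO[C@@H]1c1ccc(OCc2ccccc2)cc1 | intermediate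
12 | (2S,3R,4R,5S)-2,5-bis[4-(benzyloxy)phenyl]-N3,N4-di(quinolin-8-yl)oxolane-3,4-dicarboxamide | O=C(Nc1cccc2cccnc12)[C@@H]1[C@@H](C(=O)Nc2cccc3cccnc23)[C@@H](c2ccc(OCc3ccccc3)cc2)O[C@@H]1c1ccc(OCc2ccccc2)cc1 | intermediate
13 | di-tert-butyl N,N'-{[(2S,3R,4R,5S)-2,5-bis[4-(benzyloxy)phenyl]oxolane-3,4-diyl]dicarbonyl}bis[N-(quinolin-8-yl)carbamate] | O=C(N(C(=O)OC(C)(C)C)c1cccc2cccnc12)[C@@H]1[C@@H](C(=O)N(C(=O)OC(C)(C)C)c2cccc3cccnc23)[C@@H](c2ccc(OCc3ccccc3)cc2)O[C@@H]1c1ccc(OCc2ccccc2)cc1 | intermediate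
14 | (2S,3R,4R,5S)-2,5-bis[4-(benzyloxy)phenyl]oxolane-3,4-dicarboxylic acid | O=C(O)[C@@H]1[C@@H](C(=O)O)[C@@H](c2ccc(OCc3ccccc3)cc2)O[C@@H]1c1ccc(OCc2ccccc2)cc1 | intermediate
15 | S,S'-diphenyl (2S,3R,4R,5S)-2,5-bis[4-(benzyloxy)phenyl]oxolane-3,4-bis(carbothioate) | O=C(Sc1ccccc1)[C@@H]1[C@@H](C(=O)Sc2ccccc2)[C@@H](c2ccc(OCc3ccccc3)cc2)O[C@@H]1c1ccc(OCc2ccccc2)cc1 | intermediate
16 | resorcinol | Oc1cccc(O)c1 | starting material
17 | 1,3-bis(benzyloxy)benzene | c1ccc(COc2cccc(OCc3ccccc3)c2)cc1 | intermediate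
18 | 2,4-bis(benzyloxy)-1-bromobenzene | Brc1ccc(OCc2ccccc2)cc1OCc1ccccc1 | intermediate
19 | [2,4-bis(benzyloxy)phenyl]lithium | [Li]c1ccc(OCc2ccccc2)cc1OCc1ccccc1 | intermediate
20 | lithium [2,4-bis(benzyloxy)phenyl]tri(propan-2-yloxy)borate | [Li+].CC(C)O[B-](OC(C)C)(OC(C)C)c1ccc(OCc2ccccc2)cc1OCc1ccccc1 | intermediate
21 | [2,4-bis(benzyloxy)phenyl]boronic acid | OB(O)c1ccc(OCc2ccccc2)cc1OCc1ccccc1 | intermediate
22 | [(2S,3R,4R,5S)-2,5-bis[4-(benzyloxy)phenyl]oxolane-3,4-diyl]bis{[2,4-bis(benzyloxy)phenyl]methanone} | O=C(c1ccc(OCc2ccccc2)cc1OCc1ccccc1)[C@@H]1[C@@H](C(=O)c2ccc(OCc3ccccc3)cc2OCc2ccccc2)[C@@H](c2ccc(OCc3ccccc3)cc2)O[C@@H]1c1ccc(OCc2ccccc2)cc1 | intermediate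
23 | [(2S,3R,4R,5S)-2,5-bis(4-hydroxyphenyl)oxolane-3,4-diyl]bis[(2,4-dihydroxyphenyl)methanone] | O=C(c1ccc(O)cc1O)[C@@H]1[C@@H](C(=O)c2ccc(O)cc2O)[C@@H](c2ccc(O)cc2)O[C@@H]1c1ccc(O)cc1 | target

**Totals**
Total step count: 14.
Longest linear sequence: 9 steps (steps 2, 3, 4, 6, 7, 8, 9, 13, 14 from 4; equally long from 1 through steps 1, 3, 4, 6, 7, 8, 9, 13, 14).

**Three steps most likely to fail**

Step 6 (the new twofold C–H arylation). Risks are no turnover at the O-adjacent CH2, arrest after one arylation, C–OAc formation at the α-oxy carbon, or cis-to-trans epimerisation.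

Step 13 (Liebeskind–Srogl coupling). The bis-thioester is hindered and the ortho-substituted, electron-rich boronic acid can protodeboronate. The fallback sets out from 14 and returns at 22. The diacid 14 is condensed with MeNHOMe·HCl (EDC·HCl, HOBt, N-methylmorpholine, CH2Cl2, 0 °C) to the bis(Weinreb amide) F1. F1 is treated at −78 °C in THF with the aryllithium 19 (from 18 and n-BuLi) and quenched cold with aq. NH4Cl; the stable chelated tetrahedral intermediates collapse to 22 on work-up.

Step 3 (auxiliary-controlled cycloaddition). Fluoride may attack the acylsultam, and the facial selectivity is not secured. The fallback sets out from 4 and returns at 8. Fumaryl chloride 4 is condensed with 8-aminoquinoline (Et3N, CH2Cl2, 0 °C) to the fumaramide F2. Cycloaddition of F2 with the ylide 6 (from 3 and CsF, MeCN) gives the racemic trans-diamide, that is 8 together with its enantiomer F3. Preparative chiral SFC delivers 8, so auxiliary control is replaced by resolution.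

**Further compounds**
F1 | step 13 | (2S,3R,4R,5S)-2,5-bis[4-(benzyloxy)phenyl]-N3,N4-dimethoxy-N3,N4-dimethyloxolane-3,4-dicarboxamide | CON(C)C(=O)[C@@H]1[C@@H](C(=O)N(C)OC)[C@@H](c2ccc(OCc3ccccc3)cc2)O[C@@H]1c1ccc(OCc2ccccc2)cc1
F2 | step 3 | (E)-N1,N4-di(quinolin-8-yl)but-2-enediamide | O=C(/C=C/C(=O)Nc1cccc2cccnc12)Nc1cccc2cccnc12
F3 | step 3 | (3S,4S)-N3,N4-di(quinolin-8-yl)oxolane-3,4-dicarboxamide | O=C(Nc1cccc2cccnc12)[C@H]1[C@H](C(=O)Nc2cccc3cccnc23)COC1
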